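**Strategy.** Ring C (C1, C9a, C9, C10, C11, C12) is read as a Diels–Alder retron. Its C9–C10 edge carries the trans-disposed azepane branch and ethyl group; the opposite C9a–C1–C12–C11 edge lies between the pyrrolidine nitrogen (on C9a) and the lactone D oxygen (on C11). One thermal [4+2] between (E)-pent-2-enal and a diene made of an L-proline-derived enecarbamate (C9a=C1) joined to a 2-silyloxyfuran (C12=C11) forms C9–C9a and C10–C11 and sets C9, C9a, C10 and C11 relative to C3. The C1 hydrogen is then installed with inversion by allylic hydrogenolysis, hydrogenation sets C12/C13 and closes ring A, and the side-chain lactone and N-oxide follow.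

Key step: step 6

Remark: locants follow the target (N4; C5–C8 azepane CH2 groups; C9, C9a; C1–C3 pyrrolidine; C10 bears ethyl; C11–O and C12 carry lactone D with C13 (methyl) and C14 (C=O); C18–C21 side-chain lactone E). Rings: A azepane, B pyrrolidine, C cyclohexane, D fused lactone, E side-chain lactone. "Lower face" means the face of ring C that carries H9a. Assumption: peracid oxidation of the free base occurs on the nitrogen lone pair anti to C9a–H, which is the N configuration written in the target SMILES.

**Step 1**
Reactants: 1 N-Cbz-4-oxo-L-proline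
Product: 2 dimethylamide of 1
Conditions: Me2NH (2 M in THF), EDC·HCl, HOBt, CH2Cl2, 0 °C to rt
Reagents that add atoms: dimethylamine, CNC
Why: Carbodiimide amide coupling; the tertiary amide is a robust carboxyl surrogate that later gives the C3 aldehyde, and the stereocentre is not touched.

**Step 2**
Reactants: 2 dimethylamide
Product: 3 enecarbamate enol triflate
Conditions: NaN(SiMe3)2, THF, −78 °C; then PhNTf2, −78 to 0 °C
Reagents that add atoms: N-phenylbis(trifluoromethanesulfonimide), O=S(=O)(N(c1ccccc1)S(=O)(=O)C(F)(F)F)C(F)(F)F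
Why: Enol triflate formation by kinetic deprotonation at the CH2 between N and C=O (remote from the stereocentre) should give the C9a=C1 enecarbamate triflate without enolising C3.

**Step 3**
Reactants: 4 3-methyltetronic acid
Product: 5 butenolide triflate
Conditions: Tf2O, Et3N, CH2Cl2, −78 to 0 °C
Reagents that add atoms: trifluoromethanesulfonic anhydride, O=S(=O)(OS(=O)(=O)C(F)(F)F)C(F)(F)F
Why: O-Sulfonylation of the vinylogous acid gives the vinyl triflate coupling partner that carries C11–C14 and the C13 methyl group.

**Step 4**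
Reactants: 3 enecarbamate enol triflate; 5 butenolide triflate
Product: 7 dienamide butenolide, via pinacol boronate 6 (not isolated)
Conditions: B2pin2, PdCl2(dppf) (5 mol %), KOAc, dioxane, 80 °C; then 5, aq. K3PO4, 60 °C
Reagents that add atoms: bis(pinacolato)diboron, CC1(C)OB(OC1(C)C)B1OC(C)(C)C(C)(C)O1 (its atoms are carried only by intermediate 6)
Why: One-pot Miyaura borylation of the enol triflate followed by Suzuki–Miyaura coupling forms the C1–C12 bond; no stereocentre is created.

**Step 5**
Reactants: 7 dienamide butenolide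
Product: 8 silyloxyfuran diene
Conditions: TBSOTf, Et3N, CH2Cl2, 0 °C; used directly
Reagents that add atoms: tert-butyldimethylsilyl trifluoromethanesulfonate, CC(C)(C)[Si](C)(C)OS(=O)(=O)C(F)(F)F
Why: Soft enolisation at C11 and O-silylation convert the butenolide into the aromatic 2-silyloxyfuran, which unmasks the C12=C11 half of the diene.

**Step 6**
Reactants: 8 silyloxyfuran diene; 9 (2E)-pent-2-enal
Product: 10 Diels–Alder adduct
Conditions: toluene, 80 °C, sealed tube, trace BHT; used crude
Reagents that add atoms: none
Why: A thermal normal-electron-demand Diels–Alder reaction: the diene is the extra-annular unit C9a=C1–C12=C11 of 8, whose enecarbamate nitrogen and 2-silyloxyfuran both push electron density to C11, so that C11 bonds to the β-carbon C10 of the enal and C9a to the α-carbon C9 in a concerted but asynchronous [4+2] that leaves the C1=C12 alkene and the C13=C14 silyl ketene acetal. The closest known reaction types are the cycloadditions of 1-(acylamino)butadienes and of 3-vinylfurans with α,β-unsaturated aldehydes. Ring C is the only ring closed, by an intermolecular suprafacial [4+2] cycloaddition. C9a and C11 are set together by attack on the diene face anti to the C3 carboxamide, which is pseudoaxial because of A(1,3) strain with the N-carbamate, and since N and the furan oxygen are both "outside" substituents they end up cis; C9 is set by the endo orientation of the formyl group (C8 cis to N) and C10 by the retained (E)-geometry (ethyl trans to C8). The step needs regio-, endo- and π-facial selectivity; the first is secured by the matched polarisation of the two donors, the second by secondary overlap of the formyl group with the electron-rich diene, the third by the C3 stereocentre.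

**Step 7**
Reactants: 10 Diels–Alder adduct
Product: 11 C1 acetate
Conditions: Pb(OAc)4, CH2Cl2, −40 to 0 °C
Reagents that add atoms: lead tetraacetate, CC(=O)O[Pb](OC(C)=O)(OC(C)=O)OC(C)=O
Why: Rubottom-type acetoxylation of the silyl dienol ether with tetravalent lead should place acetate on the vinylogous γ-carbon C1 from the open lower face (anti to the C9–C10 bridge) and restore the conjugated butenolide; the α-regioisomer (acetate on C13, same face) would enter step 9 through the same allyl complex.

**Step 8**
Reactants: 11 C1 acetate; 12 dioxolanylethyl phosphonium bromide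
Product: 13 alkenyl dioxolane
Conditions: 12, KN(SiMe3)2, THF, −78 °C; then 11, −78 to 0 °C
Reagents that add atoms: none
Why: Wittig olefination with the non-stabilised ylide adds C5–C7, with C5 masked at the aldehyde level, faster than C9 can epimerise; the alkene geometry is irrelevant because it is hydrogenated later.

**Step 9**
Reactants: 13 alkenyl dioxolane
Product: 14 trans-fused butenolide
Conditions: Pd2(dba)3·CHCl3 (5 mol %), PBu3, HCO2H, Et3N, dioxane, 40 °C
Reagents that add atoms: none
Why: Tsuji–Trost-type allylic hydrogenolysis with formate: zerovalent palladium ionises the tertiary allylic acetate anti to the leaving group, the formate complex loses CO2 and passes hydride to the γ-carbon C1 on the palladium-bound upper face, so C1–H forms with inversion (H1 trans to H9a) and the butenolide stays conjugated, as in the hydrogenolysis of γ-oxygenated α,β-unsaturated esters.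

**Step 10**
Reactants: 14 trans-fused butenolide
Product: 17 tetracyclic carboxamide, via amino acetal 15 (not isolated), via iminium acetate 16 (not isolated)
Conditions: H2 (50 bar), Pd/C (10 %), AcOH–H2O 4:1, 25 to 40 °C; basic work-up
Reagents that add atoms: none
Why: Heterogeneous hydrogenation should add H2 to the tetrasubstituted butenolide from the face anti to C10 (syn to H11), giving the all-cis H11/H12/H13 lactone, and also saturates the side-chain alkene and cleaves Cbz; in the acidic aqueous medium the dioxolane hydrolyses and the amine and aldehyde close ring A by intramolecular reductive amination.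

**Step 11**
Reactants: 17 tetracyclic carboxamide
Product: 18 C3 aldehyde
Conditions: Cp2Zr(H)Cl (1.6 equiv), THF, 25 °C; aqueous work-up; used crude
Reagents that add atoms: none
Why: Partial reduction of the tertiary amide by hydrozirconation of the amide carbonyl stops at the zirconated hemiaminal and gives the aldehyde on work-up, with the lactone left intact.

**Step 12**
Reactants: 18 C3 aldehyde; 19 ethyl 2-[(trimethylsilyl)methyl]prop-2-enoate
Product: 21 α-methylene lactone, via hydroxy ester 20 (not isolated)
Conditions: SnCl4 (2.2 equiv), CH2Cl2, −78 °C; then 19, −78 to −40 °C; work-up; CF3CO2H, CH2Cl2, 25 °C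
Reagents that add atoms: none
Why: Chelation-controlled Hosomi–Sakurai allylation: SnCl4 bridges the ring nitrogen and the aldehyde oxygen and the allylsilane attacks the Cram chelate from the face away from C2, giving the threo amino alcohol (C18 S), which lactonises to the α-methylene-γ-butyrolactone.

**Step 13**
Reactants: 21 α-methylene lactone
Product: 22 free base
Conditions: H2 (1 atm), Pd/C (10 %), EtOAc, 25 °C
Reagents that add atoms: none
Why: Hydrogenation of the exocyclic methylene from the face anti to the C18 substituent should give the cis-2,4-disubstituted lactone (C20 S).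

**Step 14**
Reactants: 22 free base
Product: 23 target
Conditions: mCPBA (1.05 equiv), CH2Cl2, 0 °C; basic alumina
Reagents that add atoms: 3-chloroperoxybenzoic acid, OOC(=O)c1cccc(Cl)c1
Why: Peracid N-oxidation on the lone pair of the preferred invertomer (anti to C9a–H, on the face away from the C3 lactone) should fix the N configuration of the target.

**Compound list**

1 | N-Cbz-4-oxo-L-proline, (2S)-1-(benzyloxycarbonyl)-4-oxopyrrolidine-2-carboxylic acid | O=C(O)[C@@H]1CC(=O)CN1C(=O)OCc1ccccc1 | starting material
2 | benzyl (2S)-2-(dimethylcarbamoyl)-4-oxopyrrolidine-1-carboxylate | CN(C)C(=O)[C@@H]1CC(=O)CN1C(=O)OCc1ccccc1 | intermediate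
3 | benzyl (2S)-2-(dimethylcarbamoyl)-4-(trifluoromethylsulfonyloxy)-2,3-dihydro-1H-pyrrole-1-carboxylate | CN(C)C(=O)[C@@H]1CC(OS(=O)(=O)C(F)(F)F)=CN1C(=O)OCc1ccccc1 | intermediate
4 | 4-hydroxy-3-methylfuran-2(5H)-one (3-methyltetronic acid) | CC1=C(O)COC1=O | starting material
5 | 4-methyl-5-oxo-2,5-dihydrofuran-3-yl trifluoromethanesulfonate | CC1=C(OS(=O)(=O)C(F)(F)F)COC1=O | intermediate
6 | benzyl (2S)-2-(dimethylcarbamoyl)-4-(4,4,5,5-tetramethyl-1,3,2-dioxaborolan-2-yl)-2,3-dihydro-1H-pyrrole-1-carboxylate | CN(C)C(=O)[C@@H]1CC(B2OC(C)(C)C(C)(C)O2)=CN1C(=O)OCc1ccccc1 | intermediate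
7 | benzyl (2S)-2-(dimethylcarbamoyl)-4-(4-methyl-5-oxo-2,5-dihydrofuran-3-yl)-2,3-dihydro-1H-pyrrole-1-carboxylate | CN(C)C(=O)[C@@H]1CC(C2=C(C)C(=O)OC2)=CN1C(=O)OCc1ccccc1 | intermediate
8 | benzyl (2S)-4-[5-(tert-butyldimethylsilyloxy)-4-methylfuran-3-yl]-2-(dimethylcarbamoyl)-2,3-dihydro-1H-pyrrole-1-carboxylate | CN(C)C(=O)[C@@H]1CC(c2coc(O[Si](C)(C)C(C)(C)C)c2C)=CN1C(=O)OCc1ccccc1 | intermediate
9 | (2E)-pent-2-enal | CC/C=C/C=O | starting material
10 | Diels–Alder adduct: N-Cbz rings B/C/D tricycle with (3S)-CONMe2, C9 formyl, C10 ethyl, C1=C12 alkene and C13=C14 silyl ketene acetal (14-OTBS); H9, H9a, H11 and the carboxamide on the lower face, H10 on the upper face | CC[C@@H]1[C@@H](C=O)[C@H]2N(C(=O)OCc4ccccc4)[C@H](C(=O)N(C)C)CC2=C3C(C)=C(O[Si](C)(C)C(C)(C)C)O[C@@H]13 | intermediate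
11 | C1 acetate: as 10 but with the C12=C13 butenolide (C14=O) and a tertiary acetoxy group at C1 on the lower face (cis to H9a, rings B/C cis-fused) | CC[C@@H]1[C@@H](C=O)[C@H]2N(C(=O)OCc4ccccc4)[C@H](C(=O)N(C)C)C[C@@]2(OC(C)=O)C3=C(C)C(=O)O[C@@H]13 | intermediate
12 | [2-(1,3-dioxolan-2-yl)ethyl]triphenylphosphonium bromide | [Br-].C1COC(CC[P+](c2ccccc2)(c2ccccc2)c2ccccc2)O1 | starting material
13 | alkenyl dioxolane: as 11 with a (Z)-3-(1,3-dioxolan-2-yl)prop-1-enyl group at C9 in place of formyl | CC[C@@H]1[C@@H](/C=C\CC5OCCO5)[C@H]2N(C(=O)OCc4ccccc4)[C@H](C(=O)N(C)C)C[C@@]2(OC(C)=O)C3=C(C)C(=O)O[C@@H]13 | intermediate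
14 | trans-fused butenolide: as 13 with hydrogen in place of acetoxy at C1, H1 on the upper face (trans to H9a) | CC[C@@H]1[C@@H](/C=C\CC5OCCO5)[C@H]2N(C(=O)OCc4ccccc4)[C@H](C(=O)N(C)C)C[C@@H]2C3=C(C)C(=O)O[C@@H]13 | intermediate
15 | amino acetal: free NH, C9 3-(1,3-dioxolan-2-yl)propyl, saturated lactone D with H11, H12, H13 on the lower face | CC[C@@H]1[C@@H](CCCC5OCCO5)[C@H]2N[C@H](C(=O)N(C)C)C[C@@H]2[C@H]3[C@@H](C)C(=O)O[C@@H]13 | intermediate
16 | tetracyclic iminium acetate (C5=N4+) | CC[C@@H]1[C@H]2CCCC=[N+]3[C@H]2[C@H](C[C@H]3C(=O)N(C)C)[C@@H]2[C@H]1OC(=O)[C@@H]2C.CC(=O)[O-] | intermediate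
17 | (1R,3S,9R,9aR,10R,11S,12S,13R) rings A–D tetracycle with N,N-dimethylcarboxamide at C3 | CC[C@@H]1[C@H]2CCCCN3[C@H]2[C@H](C[C@H]3C(=O)N(C)C)[C@@H]2[C@H]1OC(=O)[C@@H]2C | intermediate
18 | the same tetracycle with a formyl group at C3 (3S) | CC[C@@H]1[C@H]2CCCCN3[C@H]2[C@H](C[C@H]3C=O)[C@@H]2[C@H]1OC(=O)[C@@H]2C | intermediate
19 | ethyl 2-[(trimethylsilyl)methyl]prop-2-enoate | C=C(C[Si](C)(C)C)C(=O)OCC | starting material
20 | (18S) hydroxy ester: C3–CH(OH)–CH2–C(=CH2)–CO2Et, threo to N | CC[C@@H]1[C@H]2CCCCN3[C@H]2[C@H](C[C@H]3[C@@H](O)CC(=C)C(=O)OCC)[C@@H]2[C@H]1OC(=O)[C@@H]2C | intermediate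
21 | 20-methylidene analogue of 22 (α-methylene lactone E, 18S) | CC[C@@H]1[C@H]2CCCCN3[C@H]2[C@H](C[C@H]3[C@@H]2CC(=C)C(=O)O2)[C@@H]2[C@H]1OC(=O)[C@@H]2C | intermediate
22 | free base, (1R,3S,9R,9aR,10R,11S,12S,13R) with 3-[(2S,4S)-4-methyl-5-oxooxolan-2-yl] | CC[C@@H]1[C@H]2CCCCN3[C@H]2[C@H](C[C@H]3[C@@H]2C[C@H](C)C(=O)O2)[C@@H]2[C@H]1OC(=O)[C@@H]2C | intermediate
23 | target (N4-oxide of 22, oxygen anti to H9a) | CC[C@@H]1[C@H]2CCCC[N@@+]3([O-])[C@H]2[C@H](C[C@H]3[C@@H]2C[C@H](C)C(=O)O2)[C@@H]2[C@H]1OC(=O)[C@@H]2C | target

**Totals.** Total step count: 14. Longest linear sequence: 13 steps (steps 1, 2 and 4–14; step 3 is a one-step side branch).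

**Steps most likely to fail**

Step 9 (allylic hydrogenolysis). Ionisation has to take place on the concave upper face and may be slow. Hydride may also be passed to the α-terminus C13, or only after facial equilibration of the allyl complex, which would return the cis ring fusion. The fallback sets out from 10 and comes back at 14; it delivers the upper-face hydrogen at C1 by a hydroxyl-directed hydrogenation instead. NaBH4 in MeOH at −40 °C reduces the formyl group of 10, and methanolysis of the silyl ketene acetal gives the β,γ-unsaturated lactone alcohol F1 (C1=C12). The C8 hydroxyl, which sits on the upper face above C1, directs [Ir(cod)(PCy3)(py)]PF6/H2 (CH2Cl2) to that face and should give the saturated lactone alcohol F2, with H1 and H12 both on the upper face (C1 correct, C12 wrong). LiN(iPr)2 (2.2 equiv) then PhSeBr gives the α-selenide F3. H2O2 gives, by syn-elimination into the ring, the trans-fused butenolide alcohol F4, which erases the wrong C12 centre. Dess–Martin periodinane gives the aldehyde F5, and Wittig olefination with the ylide of 12 as in step 8 gives 14.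

Step 6 (cycloaddition). The thermal reaction may show poor endo/exo or facial selectivity, may add across the furan's own diene, or may stop after Michael addition without ring closure. The fallback sets out from 8 and comes back at 10. The enal is replaced by S-ethyl (2E)-pent-2-enethioate activated by Et2AlCl (CH2Cl2, −78 °C), so that ring C is built by a Lewis-acid-promoted, strongly endo-biased vinylogous Mukaiyama–Michael/Mannich annulation at low temperature, giving the thioester adduct F6. iBu2AlH at −78 °C then reduces the thioester to the aldehyde 10.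

Step 10 (hydrogenation and ring A closure). Hydrogen may add to the tetrasubstituted butenolide from the upper face, or not at all, which would give the trans-lactone C12 epimer. The fallback sets out from 14 and comes back at 17; it takes facial control from substrate direction instead of surface approach. Homogeneous hydrogenation with [Ir(cod)(PCy3)(py)]PF6 in CH2Cl2, in which the C3 carboxamide on the lower face of ring B binds iridium and steers H2 to the lower face of C12=C13, should give the N-Cbz saturated lactone F7 (side-chain alkene also reduced). Hydrogenolysis in aqueous acetic acid as in step 10 then removes Cbz and closes ring A to give 17.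

**Further compounds**

F1 | step 9 | β,γ-unsaturated lactone alcohol (C1=C12, C9 hydroxymethyl, N-Cbz) | CC[C@@H]1[C@@H](CO)[C@H]2N(C(=O)OCc4ccccc4)[C@H](C(=O)N(C)C)CC2=C3C(C)C(=O)O[C@@H]13
F2 | step 9 | saturated lactone alcohol with H1 and H12 on the upper face | CC[C@@H]1[C@@H](CO)[C@H]2N(C(=O)OCc4ccccc4)[C@H](C(=O)N(C)C)C[C@@H]2[C@@H]3C(C)C(=O)O[C@@H]13
F3 | step 9 | α-phenylselenyl lactone alcohol | CC[C@@H]1[C@@H](CO)[C@H]2N(C(=O)OCc4ccccc4)[C@H](C(=O)N(C)C)C[C@@H]2[C@@H]3C(C)([Se]c6ccccc6)C(=O)O[C@@H]13
F4 | step 9 | trans-fused butenolide alcohol | CC[C@@H]1[C@@H](CO)[C@H]2N(C(=O)OCc4ccccc4)[C@H](C(=O)N(C)C)C[C@@H]2C3=C(C)C(=O)O[C@@H]13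
F5 | step 9 | trans-fused butenolide aldehyde | CC[C@@H]1[C@@H](C=O)[C@H]2N(C(=O)OCc4ccccc4)[C@H](C(=O)N(C)C)C[C@@H]2C3=C(C)C(=O)O[C@@H]13
F6 | step 6 | thioester analogue of 10 (C9–C(=O)SEt) | CC[C@@H]1[C@@H](C(=O)SCC)[C@H]2N(C(=O)OCc4ccccc4)[C@H](C(=O)N(C)C)CC2=C3C(C)=C(O[Si](C)(C)C(C)(C)C)O[C@@H]13
F7 | step 10 | N-Cbz saturated lactone with C9 3-(1,3-dioxolan-2-yl)propyl | CC[C@@H]1[C@@H](CCCC5OCCO5)[C@H]2N(C(=O)OCc4ccccc4)[C@H](C(=O)N(C)C)C[C@@H]2[C@H]3[C@@H](C)C(=O)O[C@@H]13
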